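**Retrosynthetic overview**
- Last ring (cyclohexene): [4+2] union of (12E)-9α-hydroxylabda-8(17),12,14-trien-7-one with 2-(5,7-dihydroxychromon-2-yl)-5-methoxy-1,4-benzoquinone, forming C12–C2' and C15–C3' with the quinone ring exo.
- Key bond: C9–O. It is made by α-face epoxidation of a Δ8(9) alkene, fixes the carbinol centre, and later, as an aluminium alkoxide, anchors and steers the cycloaddition.
- Ring B functionality: epoxide → 9α-hydroxy-8(17)-ene, C7 oxygen by SeO2, side chain by two Wittig reactions; rings A and B come intact from (+)-sclareolide.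
- Quinone partner: C–O ring closure of a 1,3-diketone to the chromone (phloroacetophenone + 2,4,5-trimethoxybenzoyl chloride), then oxidative demethylation to the methoxyquinone.
- Ring order: A/B (chiral pool) → chromone pyranone ring → quinone ring → cyclohexene ring (final step).

Assumption: labdane numbering (C1–C20) is used for the terpenoid part, the quinone-derived ring is C1'–C6' (C2' carries the chromonyl group, C5' the OMe), chromone atoms carry double primes; the target SMILES reads as 5S,9S,10S,12R,2'S,3'R, i.e. normal labdane series with 9α-OH, and the chromonyl group cis to C11 and to H-3'.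

Step 1
Reactants: 1 (+)-sclareolide
Product: 2 isopropyl (5S,10S)-13,14,15,16-tetranorlabd-8-en-12-oate
Conditions: conc. H2SO4 (cat.), i-PrOH, 82 °C
Reagents that add atoms: propan-2-ol, CC(C)O
Why: Acid-mediated alkyl–oxygen cleavage of the tertiary lactone (E1) with Fischer esterification gives mainly the thermodynamically favoured tetrasubstituted Δ8(9) alkene (minor Δ7 and Δ8(17) isomers removed on AgNO3-impregnated silica), C5 and C10 are untouched, and the isopropyl ester is chosen so that Al(Oi-Pr)3 in step 3 cannot scramble it.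

Step 2
Reactants: 2 isopropyl (5S,10S)-13,14,15,16-tetranorlabd-8-en-12-oate
Product: 3 isopropyl 8α,9α-epoxy-13,14,15,16-tetranorlabdan-12-oate
Conditions: mCPBA, CH2Cl2, 0 °C
Reagents that add atoms: 3-chloroperoxybenzoic acid, OOC(=O)c1cccc(Cl)c1
Why: Prilezhaev epoxidation of the electron-rich tetrasubstituted alkene occurs on the α face, anti to the axial C10 methyl group, so the C9–O bond of the later carbinol is formed with the 9α configuration.

Step 3
Reactants: 3 isopropyl 8α,9α-epoxy-13,14,15,16-tetranorlabdan-12-oate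
Product: 4 isopropyl 9α-hydroxy-13,14,15,16-tetranorlabd-8(17)-en-12-oate
Conditions: Al(Oi-Pr)3, toluene, 110 °C; aq. potassium sodium tartrate
Reagents that add atoms: none
Why: Aluminium alkoxide-mediated epoxide-to-allylic-alcohol isomerisation (syn β-elimination within the Al-bound epoxide) breaks C8–O rather than C9–O because positive charge at C9 is disfavoured by the β-ester, and it removes an unhindered C17 methyl hydrogen, giving the 8(17)-methylene and the tertiary 9α-OH with retention at C9, without the ester enolisation a strong base would cause.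

Step 4
Reactants: 4 isopropyl 9α-hydroxy-13,14,15,16-tetranorlabd-8(17)-en-12-oate
Product: 5 isopropyl 7α,9α-dihydroxy-13,14,15,16-tetranorlabd-8(17)-en-12-oate
Conditions: SeO2 (cat.), t-BuOOH, CH2Cl2, 23 °C
Reagents that add atoms: selenium dioxide (relays the oxygen), O=[Se]=O; tert-butyl hydroperoxide (stoichiometric oxygen source), CC(C)(C)OO
Why: Riley allylic oxidation (ene reaction then [2,3]-shift) can only occur at C7 because C9 carries no hydrogen, and removal of the axial 7α-H delivers the 7α-OH (this centre is erased in step 8, and any 7-ketone formed is returned to the alcohol in step 5).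

Step 5
Reactants: 5 isopropyl 7α,9α-dihydroxy-13,14,15,16-tetranorlabd-8(17)-en-12-oate
Product: 6 7α,9α-dihydroxy-13,14,15,16-tetranorlabd-8(17)-en-12-al
Conditions: i-Bu2AlH (3.3 equiv), CH2Cl2, −78 °C; aq. potassium sodium tartrate
Reagents that add atoms: none
Why: Partial hydride reduction of the ester stops at the tetrahedral aluminium hemiacetal, which is held as a chelate by the neighbouring C9 aluminium alkoxide at −78 °C and collapses to the aldehyde only on work-up.

Step 6
Reactants: 6 7α,9α-dihydroxy-13,14,15,16-tetranorlabd-8(17)-en-12-al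
Product: 7 (12E)-7α,9α-dihydroxy-15-norlabda-8(17),12-dien-14-al
Conditions: Ph3P=C(CH3)CHO, toluene, 70 °C
Reagents that add atoms: 2-(triphenylphosphoranylidene)propanal, CC(C=O)=P(c1ccccc1)(c1ccccc1)c1ccccc1
Why: Wittig reaction with a formyl-stabilised ylide sets the trisubstituted C12=C13 bond as E (>95:5) under nearly neutral conditions that should spare the β-hydroxy aldehyde from retro-aldol cleavage.

Step 7
Reactants: 7 (12E)-7α,9α-dihydroxy-15-norlabda-8(17),12-dien-14-al
Product: 8 (12E)-labda-8(17),12,14-triene-7α,9α-diol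
Conditions: Ph3PCH3Br, KN(SiMe3)2 (3.5 equiv each), THF, −78 → 0 °C
Reagents that add atoms: methyltriphenylphosphonium bromide, C[P+](c1ccccc1)(c1ccccc1)c1ccccc1.[Br-]
Why: Wittig methylenation of the enal is fast at −78 °C (excess ylide covers the two OH groups) and gives the 1,3-diene without changing the C12=C13 geometry.

Step 8
Reactants: 8 (12E)-labda-8(17),12,14-triene-7α,9α-diol
Product: 9 (12E)-9α-hydroxylabda-8(17),12,14-trien-7-one
Conditions: MnO2, CH2Cl2, 23 °C
Reagents that add atoms: none
Why: MnO2 oxidises only the allylic secondary alcohol to the exo-methylene ketone, leaving the tertiary C9–OH and the diene untouched.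

Step 9
Reactants: 10 2,4,5-trimethoxybenzoic acid
Product: 11 2,4,5-trimethoxybenzoyl chloride
Conditions: (COCl)2, DMF (cat.), CH2Cl2, 0 → 23 °C
Reagents that add atoms: oxalyl chloride, O=C(Cl)C(Cl)=O
Why: Standard acid chloride formation through the chloroiminium (Vilsmeier-type) intermediate.

Step 10
Reactants: 11 2,4,5-trimethoxybenzoyl chloride; 12 2',4',6'-trihydroxyacetophenone
Product: 14 5,7-dihydroxy-2-(2,4,5-trimethoxyphenyl)-4H-chromen-4-one, via diketone 13 (not isolated)
Conditions: LiN(SiMe3)2 (4.2 equiv), THF, −78 → 23 °C; aq. HCl; crude in AcOH, H2SO4 (cat.), 95 °C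
Reagents that add atoms: none
Why: C-acylation of the lithium polyanion (three phenoxides plus the enolate) by the aroyl chloride gives the 1,3-diketone, and acid-catalysed attack of an ortho phenol on the aryl ketone with loss of water closes the pyranone ring through the new O1''–C2'' bond (Baker–Venkataraman-type diketone cyclodehydration).

Step 11
Reactants: 14 5,7-dihydroxy-2-(2,4,5-trimethoxyphenyl)-4H-chromen-4-one
Product: 15 2-(5,7-dihydroxy-4-oxo-4H-chromen-2-yl)-5-methoxy-1,4-benzoquinone
Conditions: (NH4)2Ce(NO3)6 (2.3 equiv), MeCN/H2O, 0 °C, 10 min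
Reagents that add atoms: water, O
Why: Oxidative demethylation by tetravalent cerium: the electron-rich 1,2,4-trimethoxyarene is oxidised, water attacks the para-related methoxy-bearing carbons with loss of two methanol molecules, and the remaining OMe ends up as the vinylogous ester, while the hydrogen-bonded, carbonyl-deactivated phenols of the chromone react more slowly.

Step 12
Reactants: 9 (12E)-9α-hydroxylabda-8(17),12,14-trien-7-one; 15 2-(5,7-dihydroxy-4-oxo-4H-chromen-2-yl)-5-methoxy-1,4-benzoquinone
Product: 19 CNP0241859.1 (5S,9S,10S,12R,2'S,3'R), via diene aluminium alkoxide 16 (not isolated), via aluminated quinone 17 (not isolated), via aluminated cycloadduct 18 (not isolated)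
Conditions: MeAl(OAr)2 (Ar = 2,6-di-tert-butyl-4-methylphenyl; 1.05 equiv on 9 at 23 °C, 2.1 equiv on 15 at −78 → 0 °C), toluene/CH2Cl2; combine at −78 °C, then −20 °C; 1 M HCl, 0 °C
Reagents that add atoms: none
Why: Proposed new method: an alkoxide-tethered, exo-selective Diels–Alder reaction in which the C9–O bond is turned by MeAl(OAr)2 into a bulky, non-chelating aluminium alkoxide bis(aryloxide) (the two phenols of 15 are masked the same way) that binds the more basic vinylogous-ester carbonyl C1'=O and delivers C2'=C3' through an eight-membered C9–O–Al←O=C1' bridged transition structure; because C12 sits anti to C10 about C9–C11 and the C13 methyl (A(1,3) strain) keeps C9 on the side away from it, O9 lies over the Re face of C12 and the quinone adds there (12R), the bridge can close only with the quinone ring exo (otherwise the aryloxide-laden aluminium would sit under the C13 methyl), which puts the chromonyl endo and cis to C11 (2'S) with cis ring fusion (3'R), and C1'=O activation makes C3' the electrophilic partner of C15; the closest known reaction types are magnesium- or aluminium-alkoxide-templated Diels–Alder reactions of dienols with acrylates and exo-selective Diels–Alder reactions promoted by bulky aluminium aryloxides.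

**Compound list**
1 | (+)-sclareolide | C[C@]12CCCC(C)(C)[C@@H]1CC[C@@]1(C)OC(=O)C[C@H]21 | starting material
2 | isopropyl (5S,10S)-13,14,15,16-tetranorlabd-8-en-12-oate | CC(C)OC(=O)CC1=C(C)CC[C@H]2C(C)(C)CCC[C@]12C | intermediate
3 | isopropyl 8α,9α-epoxy-13,14,15,16-tetranorlabdan-12-oate | CC(C)OC(=O)C[C@@]12O[C@]1(C)CC[C@H]1C(C)(C)CCC[C@]21C | intermediate
4 | isopropyl 9α-hydroxy-13,14,15,16-tetranorlabd-8(17)-en-12-oate | CC(C)OC(=O)C[C@@]1(O)C(=C)CC[C@H]2C(C)(C)CCC[C@]12C | intermediate
5 | isopropyl 7α,9α-dihydroxy-13,14,15,16-tetranorlabd-8(17)-en-12-oate | CC(C)OC(=O)C[C@@]1(O)C(=C)[C@H](O)C[C@H]2C(C)(C)CCC[C@]12C | intermediate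
6 | 7α,9α-dihydroxy-13,14,15,16-tetranorlabd-8(17)-en-12-al | O=CC[C@@]1(O)C(=C)[C@H](O)C[C@H]2C(C)(C)CCC[C@]12C | intermediate
7 | (12E)-7α,9α-dihydroxy-15-norlabda-8(17),12-dien-14-al | O=C/C(C)=C/C[C@@]1(O)C(=C)[C@H](O)C[C@H]2C(C)(C)CCC[C@]12C | intermediate
8 | (12E)-labda-8(17),12,14-triene-7α,9α-diol | C=C/C(C)=C/C[C@@]1(O)C(=C)[C@H](O)C[C@H]2C(C)(C)CCC[C@]12C | intermediate
9 | (12E)-9α-hydroxylabda-8(17),12,14-trien-7-one | C=C/C(C)=C/C[C@@]1(O)C(=C)C(=O)C[C@H]2C(C)(C)CCC[C@]12C | intermediate
10 | 2,4,5-trimethoxybenzoic acid | COc1cc(OC)c(cc1OC)C(=O)O | starting material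
11 | 2,4,5-trimethoxybenzoyl chloride | COc1cc(OC)c(cc1OC)C(=O)Cl | intermediate
12 | 2',4',6'-trihydroxyacetophenone | CC(=O)c1c(O)cc(O)cc1O | starting material
13 | 1-(2,4,6-trihydroxyphenyl)-3-(2,4,5-trimethoxyphenyl)propane-1,3-dione | COc1cc(OC)c(cc1OC)C(=O)CC(=O)c1c(O)cc(O)cc1O | intermediate
14 | 5,7-dihydroxy-2-(2,4,5-trimethoxyphenyl)-4H-chromen-4-one | COc1cc(OC)c(cc1OC)-c1cc(=O)c2c(O)cc(O)cc2o1 | intermediate
15 | 2-(5,7-dihydroxy-4-oxo-4H-chromen-2-yl)-5-methoxy-1,4-benzoquinone | COC1=CC(=O)C(=CC1=O)c1cc(=O)c2c(O)cc(O)cc2o1 | intermediate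
16 | 9-O-[bis(2,6-di-tert-butyl-4-methylphenoxy)aluminio] derivative of the diene (12E)-9α-hydroxylabda-8(17),12,14-trien-7-one | C=C/C(C)=C/C[C@@]1(O[Al](Oc2c(C(C)(C)C)cc(C)cc2C(C)(C)C)Oc2c(C(C)(C)C)cc(C)cc2C(C)(C)C)C(=C)C(=O)C[C@H]2C(C)(C)CCC[C@]12C | intermediate
17 | 5'',7''-bis-O-[bis(2,6-di-tert-butyl-4-methylphenoxy)aluminio] derivative of the chromonyl methoxyquinone | COC1=CC(=O)C(=CC1=O)c1cc(=O)c2c(O[Al](Oc3c(C(C)(C)C)cc(C)cc3C(C)(C)C)Oc3c(C(C)(C)C)cc(C)cc3C(C)(C)C)cc(O[Al](Oc3c(C(C)(C)C)cc(C)cc3C(C)(C)C)Oc3c(C(C)(C)C)cc(C)cc3C(C)(C)C)cc2o1 | intermediate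
18 | 9,5'',7''-tris-O-[bis(2,6-di-tert-butyl-4-methylphenoxy)aluminio] derivative of the cycloadduct | C=C1C(=O)C[C@H]2C(C)(C)CCC[C@]2(C)[C@@]1(O[Al](Oc3c(C(C)(C)C)cc(C)cc3C(C)(C)C)Oc3c(C(C)(C)C)cc(C)cc3C(C)(C)C)C[C@@H]1C(C)=CC[C@H]2C(=O)C(OC)=CC(=O)[C@@]12c1cc(=O)c2c(O[Al](Oc3c(C(C)(C)C)cc(C)cc3C(C)(C)C)Oc3c(C(C)(C)C)cc(C)cc3C(C)(C)C)cc(O[Al](Oc3c(C(C)(C)C)cc(C)cc3C(C)(C)C)Oc3c(C(C)(C)C)cc(C)cc3C(C)(C)C)cc2o1 | intermediate
19 | CNP0241859.1: cis-fused exo cycloadduct (5S,9S,10S,12R,2'S,3'R), C12–C2' and C15–C3' bonds, chromonyl on C2' cis to C11 and to H-3' | C=C1C(=O)C[C@H]2C(C)(C)CCC[C@]2(C)[C@@]1(O)C[C@@H]1C(C)=CC[C@H]2C(=O)C(OC)=CC(=O)[C@@]12c1cc(=O)c2c(O)cc(O)cc2o1 | target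

**Step count**
Total: 12 steps. Longest linear sequence: 9 steps (steps 1–8, then step 12); the quinone branch is 3 steps (9–11).

**Three steps most likely to fail**

Step 12 (the new step). The exo and Re-face preference comes from a conformational model, not from experiment, and the aluminium alkoxide may be too hindered to bind the quinone or may bind the wrong carbonyl, so the endo or Si-face adducts could dominate. Fallback with known chemistry: set out from 9 and 15 and run the plain, metal-free thermal Diels–Alder reaction (CH2Cl2, 12 kbar, 23 °C, or toluene, 60 °C). Only the C9–OH···O=C1' hydrogen bond and the innate polarisation of the quinone steer this reaction. The regio- and stereoisomeric adducts are separated by preparative HPLC, and the route is rejoined at 19. New compounds on this way: none F0.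

Step 3. The epoxide may open towards the Δ7 alkene or at C9–O, and the β-hydroxy ester aluminate may fragment at 110 °C. Fallback: set out from epoxy ester 3 and remove the acidic ester before the epoxide is opened. LiAlH4 (THF, 0 °C) gives 8α,9α-epoxy-13,14,15,16-tetranorlabdan-12-ol F1. Diethylaluminium 2,2,6,6-tetramethylpiperidide (4 equiv, benzene, 0 °C), the classical hindered amide base for this isomerisation, takes a C17 proton and gives 13,14,15,16-tetranorlabd-8(17)-ene-9α,12-diol F2. SeO2/t-BuOOH then gives 13,14,15,16-tetranorlabd-8(17)-ene-7α,9α,12-triol F3. PhI(OAc)2 with catalytic TEMPO oxidises only the primary alcohol, and the route is rejoined at aldehyde 6.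

Step 11. The free 7''-phenol of the phloroglucinol-type ring may be oxidised or nitrated by the cerium reagent. Fallback: set out from flavone 14 and protect first. TBSCl/imidazole (DMF) silylates only the free 7-OH (the 5-OH is locked in a hydrogen bond to the C4 carbonyl) and gives 7-(tert-butyldimethylsilyloxy)-5-hydroxy-2-(2,4,5-trimethoxyphenyl)-4H-chromen-4-one F4. (NH4)2Ce(NO3)6 then gives 2-[7-(tert-butyldimethylsilyloxy)-5-hydroxy-4-oxo-4H-chromen-2-yl]-5-methoxy-1,4-benzoquinone F5. HF·pyridine (THF, 0 °C) removes the silyl group, and the route is rejoined at quinone 15.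

**Further compounds**
F1 | step 3 | 8α,9α-epoxy-13,14,15,16-tetranorlabdan-12-ol | OCC[C@@]12O[C@]1(C)CC[C@H]1C(C)(C)CCC[C@]21C
F2 | step 3 | 13,14,15,16-tetranorlabd-8(17)-ene-9α,12-diol | OCC[C@@]1(O)C(=C)CC[C@H]2C(C)(C)CCC[C@]12C
F3 | step 3 | 13,14,15,16-tetranorlabd-8(17)-ene-7α,9α,12-triol | OCC[C@@]1(O)C(=C)[C@H](O)C[C@H]2C(C)(C)CCC[C@]12C
F4 | step 11 | 7-(tert-butyldimethylsilyloxy)-5-hydroxy-2-(2,4,5-trimethoxyphenyl)-4H-chromen-4-one | COc1cc(OC)c(cc1OC)-c1cc(=O)c2c(O)cc(O[Si](C)(C)C(C)(C)C)cc2o1
F5 | step 11 | 2-[7-(tert-butyldimethylsilyloxy)-5-hydroxy-4-oxo-4H-chromen-2-yl]-5-methoxy-1,4-benzoquinone | COC1=CC(=O)C(=CC1=O)c1cc(=O)c2c(O)cc(O[Si](C)(C)C(C)(C)C)cc2o1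
F0 | step 12 | none | none
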